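## Retrosynthetic overview

1. Target 26 comes from peroxyketal 25, made by SN2 inversion of the side-chain allylic mesylate; the skeleton is joined by a B-alkyl Suzuki coupling of vinyl left fragment 20 with enol triflate right fragment 12.
2. Both fragments come from one cyclopentanone, 7, built from 2-methylcyclopentane-1,3-dione, acrolein and 2-bromopropene (Michael addition, asymmetric Nozaki–Hiyama–Kishi reaction, CBS desymmetrisation).
3. Right fragment: one-carbon ring expansion of the cyclopentanone with diazoethane (the CH2 migrates), then enol triflate formation.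
4. Left fragment: double Mitsunobu inversion of 7, oxepane closure, spiro vinyl epoxide, then a palladium-triggered semipinacol ring expansion (the quaternary carbon migrates) to ring B; MeLi/CeCl3 sets the tertiary carbinol.
5. Ring order: cyclopentane (from the start), then oxepane, then cyclohexane ring B by ring expansion; the cyclohexene of the right fragment is made by ring expansion in parallel.

Assumption: the senses of induction in steps 2 and 3 are assigned from the accepted models (the antipodal ligand is used if a sense proves opposite), and diazoethane solution, allyldiphenylsulfonium tetrafluoroborate and 2-methoxyprop-2-yl hydroperoxide are reagents prepared by standard procedures.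

Locants: left bicycle as 1-benzoxepine (O1, C2, C3, C4, C5, C5a, C6–C9, C9a); its cyclopentane precursors as cyclopenta[b]oxepine (O1, C2–C5, C5a, C6–C8, C8a). Some descriptors change between intermediates only because CIP priorities change, not the geometry.

## Route

Step 1
Reactants: 1 2-methylcyclopentane-1,3-dione; 2 acrolein
Product: 3 3-(1-methyl-2,5-dioxocyclopentyl)propanal
Conditions: H2O, rt
Reagents that add atoms: none
Why: Michael addition of the acidic 2-substituted 1,3-dione to acrolein gives the quaternary carbon, which is still prochiral, so no stereocentre is formed.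

Step 2
Reactants: 3 3-(1-methyl-2,5-dioxocyclopentyl)propanal; 4 2-bromopropene
Product: 6 2-[(3R)-3-hydroxy-4-methylpent-4-en-1-yl]-2-methylcyclopentane-1,3-dione, via trimethylsilyl ether 5 (not isolated)
Conditions: CrCl2 (10 mol %), (S)-N-[2-(4-isopropyl-4,5-dihydro-1,3-oxazol-2-yl)-6-methylphenyl]methanesulfonamide (11 mol %), Et3N, NiCl2·(2,9-dimethyl-1,10-phenanthroline) (2 mol %), Mn powder, Me3SiCl, LiCl, MeCN, rt; then 1 M HCl
Reagents that add atoms: none
Why: Catalytic asymmetric Nozaki–Hiyama–Kishi alkenylation, in which the alkenylchromium species adds only to the aldehyde (the ketones are inert) and the chiral sulfonamide ligand on chromium sets the (3R)-carbinol.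

Step 3
Reactants: 6 2-[(3R)-3-hydroxy-4-methylpent-4-en-1-yl]-2-methylcyclopentane-1,3-dione
Product: 7 (2R,3R)-3-hydroxy-2-[(3R)-3-hydroxy-4-methylpent-4-en-1-yl]-2-methylcyclopentan-1-one
Conditions: (S)-2-methyl-CBS-oxazaborolidine (20 mol %), catecholborane (2.5 equiv), toluene, −78 °C; then MeOH, aq. NaOH
Reagents that add atoms: none
Why: Corey–Bakshi–Shibata reduction used as a desymmetrisation, in which the catalyst gives the (R)-carbinol and hydride attack anti to the larger C2 substituent selects the carbonyl, fixing the quaternary centre (2R) with OH cis to the side chain; catecholborane does not hydroborate the alkene at −78 °C.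

Step 4
Reactants: 7 (2R,3R)-3-hydroxy-2-[(3R)-3-hydroxy-4-methylpent-4-en-1-yl]-2-methylcyclopentan-1-one
Product: 9 (2R,3R)-3-(tert-butyldimethylsilyloxy)-2-methyl-2-[(3R)-4-methyl-3-(triethylsilyloxy)pent-4-en-1-yl]cyclopentan-1-one, via mono(triethylsilyl) ether 8 (not isolated)
Conditions: Et3SiCl (1.05 equiv), imidazole, CH2Cl2, −40 °C; then t-BuMe2SiOTf, 2,6-lutidine, −78 to 0 °C
Reagents that add atoms: chlorotriethylsilane CC[Si](Cl)(CC)CC; tert-butyldimethylsilyl trifluoromethanesulfonate CC(C)(C)[Si](C)(C)OS(=O)(=O)C(F)(F)F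
Why: Sequential silylation by steric differentiation, the unhindered allylic hydroxyl taking the triethylsilyl group first and the neopentyl ring hydroxyl then needing the silyl triflate; no stereocentre changes.

Step 5
Reactants: 9 (2R,3R)-3-(tert-butyldimethylsilyloxy)-2-methyl-2-[(3R)-4-methyl-3-(triethylsilyloxy)pent-4-en-1-yl]cyclopentan-1-one
Product: 10 (2R,3R)-3-(tert-butyldimethylsilyloxy)-2,6-dimethyl-2-[(3R)-4-methyl-3-(triethylsilyloxy)pent-4-en-1-yl]cyclohexan-1-one (C6 epimer mixture)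
Conditions: CH3CHN2 (Et2O solution, 3 equiv), Sc(OTf)3 (10 mol %), toluene, −78 to −20 °C
Reagents that add atoms: diazoethane CC=[N+]=[N-]
Why: Lewis-acid-catalysed diazoalkane homologation (Tiffeneau–Demjanov-type 1,2-shift), in which the betaine loses N2 with migration of the less substituted CH2, so CH(CH3) is inserted on the side away from the quaternary carbon; the new α-methyl centre is a mixture that is erased in step 6.

Step 6
Reactants: 10 (2R,3R)-3-(tert-butyldimethylsilyloxy)-2,6-dimethyl-2-[(3R)-4-methyl-3-(triethylsilyloxy)pent-4-en-1-yl]cyclohexan-1-one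
Product: 12 (5R,6R)-5-(tert-butyldimethylsilyloxy)-2,6-dimethyl-6-[(3R)-4-methyl-3-(triethylsilyloxy)pent-4-en-1-yl]cyclohex-1-en-1-yl trifluoromethanesulfonate, via potassium enolate 11 (not isolated)
Conditions: KN(SiMe3)2, THF, −78 °C; then PhNTf2, −78 to 0 °C
Reagents that add atoms: N-phenylbis(trifluoromethanesulfonimide) O=S(=O)(N(c1ccccc1)S(=O)(=O)C(F)(F)F)C(F)(F)F
Why: Enol triflate formation that is regiospecific because the only α-hydrogen sits on the methyl-bearing carbon, giving the tetrasubstituted enol triflate.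

Step 7
Reactants: 7 (2R,3R)-3-hydroxy-2-[(3R)-3-hydroxy-4-methylpent-4-en-1-yl]-2-methylcyclopentan-1-one
Product: 13 (1S,2R)-2-methyl-2-[(3S)-4-methyl-3-(4-nitrobenzoyloxy)pent-4-en-1-yl]-3-oxocyclopentyl 4-nitrobenzoate
Conditions: 4-O2NC6H4CO2H, PPh3, DIAD (4 equiv each), toluene, 0 to 50 °C
Reagents that add atoms: 4-nitrobenzoic acid O=C(O)c1ccc(cc1)[N+](=O)[O-]
Why: Double Mitsunobu reaction, in which both secondary alcohols are displaced by 4-nitrobenzoate with SN2 inversion, giving the (3S) side-chain centre and the ring carbinol cis to the methyl group that the left fragment needs; the quaternary centre is untouched.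

Step 8
Reactants: 13 (1S,2R)-2-methyl-2-[(3S)-4-methyl-3-(4-nitrobenzoyloxy)pent-4-en-1-yl]-3-oxocyclopentyl 4-nitrobenzoate
Product: 14 (2R,3S)-3-hydroxy-2-[(3S)-3-hydroxy-4-methylpent-4-en-1-yl]-2-methylcyclopentan-1-one
Conditions: K2CO3 (cat.), MeOH, 0 °C
Reagents that add atoms: none
Why: Base-catalysed transesterification frees both alcohols with retention, the activated nitrobenzoates cleaving at 0 °C before retro-aldol of the β-hydroxy ketone can compete.

Step 9
Reactants: 14 (2R,3S)-3-hydroxy-2-[(3S)-3-hydroxy-4-methylpent-4-en-1-yl]-2-methylcyclopentan-1-one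
Product: 15 (2R,3S)-2-[(3S)-3-(tert-butyldimethylsilyloxy)-4-methylpent-4-en-1-yl]-3-hydroxy-2-methylcyclopentan-1-one
Conditions: t-BuMe2SiCl, imidazole, DMF, 0 °C
Reagents that add atoms: tert-butyldimethylsilyl chloride CC(C)(C)[Si](C)(C)Cl
Why: Selective silylation of the unhindered allylic hydroxyl leaves the neopentyl ring hydroxyl free for the etherification.

Step 10
Reactants: 15 (2R,3S)-2-[(3S)-3-(tert-butyldimethylsilyloxy)-4-methylpent-4-en-1-yl]-3-hydroxy-2-methylcyclopentan-1-one
Product: 17 (3S,5aR,8aS)-3-(tert-butyldimethylsilyloxy)-2,2,5a-trimethyloctahydro-6H-cyclopenta[b]oxepin-6-one (trans-fused), via organomercury trifluoroacetate 16 (not isolated)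
Conditions: Hg(OCOCF3)2, CH3NO2, −20 to 0 °C; then n-Bu3SnH, THF, 0 °C
Reagents that add atoms: none
Why: Intramolecular alkoxymercuration–demercuration, in which the ring hydroxyl opens the mercurinium ion at the tertiary carbon (Markovnikov, 7-exo), the hydroxyl being trans to the side chain makes the oxepane trans-fused, and tin hydride replaces mercury by hydrogen to leave the gem-dimethyl group without reducing the ketone.

Step 11
Reactants: 17 (3S,5aR,8aS)-3-(tert-butyldimethylsilyloxy)-2,2,5a-trimethyloctahydro-6H-cyclopenta[b]oxepin-6-one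
Product: 18 (3S,5aR,8aS)-3-(tert-butyldimethylsilyloxy)-2,2,5a-trimethyl-3'-vinyloctahydrospiro[cyclopenta[b]oxepine-6,2'-oxirane] (epoxide diastereomer mixture)
Conditions: allyldiphenylsulfonium tetrafluoroborate, t-BuLi, THF, −78 °C; then 17, −78 °C to rt
Reagents that add atoms: allyldiphenylsulfonium tetrafluoroborate C=CC[S+](c1ccccc1)c1ccccc1.F[B-](F)(F)F
Why: Sulfonium ylide epoxidation (Corey–Chaykovsky type), in which the allylide adds through its α-carbon and the betaine closes to the vinyl oxirane; both new centres are destroyed or reset in step 12, so the mixture is used as such.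

Step 12
Reactants: 18 (3S,5aR,8aS)-3-(tert-butyldimethylsilyloxy)-2,2,5a-trimethyl-3'-vinyloctahydrospiro[cyclopenta[b]oxepine-6,2'-oxirane]
Product: 19 (3S,5aS,6S,9aS)-3-(tert-butyldimethylsilyloxy)-6-ethenyl-2,2,5a-trimethyloctahydro-1-benzoxepin-7(2H)-one
Conditions: Pd2(dba)3·CHCl3 (5 mol %), P(OPh)3 (30 mol %), toluene, 60 °C
Reagents that add atoms: none
Why: Proposed new method: zerovalent palladium should ionise the allylic C–O bond of the vinyl epoxide to a zwitterionic alkoxide/π-allylpalladium species (closest known reactions: palladium-catalysed isomerisation of vinyl epoxides and the palladium-catalysed Wagner–Meerwein ring expansion of vinyl- and allenylcyclobutanols, which rely on strain in the carbocycle); here the carbinol carbon carries no hydrogen, so diene formation is shut off and epoxide re-closure is reversible, leaving the semipinacol 1,2-shift of the electron-rich quaternary carbon onto the allyl terminus anti to palladium, driven by C=O formation and release of epoxide strain, as the irreversible exit that builds ring B; the migrating carbon keeps its configuration, and π–σ–π equilibration of the allyl lets the chair-like transition state place the vinyl group equatorial, which is also the thermodynamic C6 epimer (6S).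

Step 13
Reactants: 19 (3S,5aS,6S,9aS)-3-(tert-butyldimethylsilyloxy)-6-ethenyl-2,2,5a-trimethyloctahydro-1-benzoxepin-7(2H)-one
Product: 20 (3S,5aS,6S,7R,9aS)-3-(tert-butyldimethylsilyloxy)-6-ethenyl-2,2,5a,7-tetramethyldecahydro-1-benzoxepin-7-ol
Conditions: MeLi, CeCl3, THF, −78 °C
Reagents that add atoms: methyllithium [Li]C
Why: Organocerium 1,2-addition, which is non-basic so the β,γ-unsaturated ketone is neither enolised nor conjugated; the axial face of the carbonyl is blocked by the axial angular methyl in the 1,3-position, so methyl enters equatorially and the tertiary hydroxyl is axial (7R).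

Step 14
Reactants: 20 (3S,5aS,6S,7R,9aS)-3-(tert-butyldimethylsilyloxy)-6-ethenyl-2,2,5a,7-tetramethyldecahydro-1-benzoxepin-7-ol; 12 (5R,6R)-5-(tert-butyldimethylsilyloxy)-2,6-dimethyl-6-[(3R)-4-methyl-3-(triethylsilyloxy)pent-4-en-1-yl]cyclohex-1-en-1-yl trifluoromethanesulfonate
Product: 22 (3S,5aS,6S,7R,9aS)-3-(tert-butyldimethylsilyloxy)-6-{2-[(5R,6S)-5-(tert-butyldimethylsilyloxy)-2,6-dimethyl-6-[(3R)-4-methyl-3-(triethylsilyloxy)pent-4-en-1-yl]cyclohex-1-en-1-yl]ethyl}-2,2,5a,7-tetramethyldecahydro-1-benzoxepin-7-ol, via B-alkyl-9-BBN adduct 21 (not isolated)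
Conditions: 9-BBN, THF, rt; then 12, PdCl2(dppf) (10 mol %), AsPh3, Cs2CO3, DMF/H2O, 50 °C
Reagents that add atoms: none
Why: Hydroboration followed by B-alkyl Suzuki–Miyaura coupling, in which 9-BBN adds to the terminal carbon of the only alkene in 20 and the alkylborane couples with the enol triflate to form the C(sp3)–C(sp2) bond of the two-carbon link; no stereocentre is affected and the allylic silyl ether is inert to palladium.

Step 15
Reactants: 22 the coupled tris-silyl ether
Product: 23 (3S,5aS,6S,7R,9aS)-3-(tert-butyldimethylsilyloxy)-6-{2-[(5R,6S)-5-(tert-butyldimethylsilyloxy)-6-[(3R)-3-hydroxy-4-methylpent-4-en-1-yl]-2,6-dimethylcyclohex-1-en-1-yl]ethyl}-2,2,5a,7-tetramethyldecahydro-1-benzoxepin-7-ol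
Conditions: PPTS (cat.), MeOH/CH2Cl2, 0 °C
Reagents that add atoms: none
Why: Acid-catalysed methanolysis removes the unhindered allylic triethylsilyl ether much faster than the two neopentyl tert-butyldimethylsilyl ethers.

Step 16
Reactants: 23 the allylic alcohol
Product: 25 (3S,5aS,6S,7R,9aS)-3-(tert-butyldimethylsilyloxy)-6-{2-[(5R,6S)-5-(tert-butyldimethylsilyloxy)-6-[(3S)-3-[(2-methoxypropan-2-yl)peroxy]-4-methylpent-4-en-1-yl]-2,6-dimethylcyclohex-1-en-1-yl]ethyl}-2,2,5a,7-tetramethyldecahydro-1-benzoxepin-7-ol, via allylic methanesulfonate 24 (not isolated)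
Conditions: MsCl, Et3N, CH2Cl2, −40 °C; then MeOC(CH3)2OOH, CsOH·H2O, DMF, −40 to 0 °C
Reagents that add atoms: 2-methoxyprop-2-yl hydroperoxide COC(C)(C)OO
Why: Mesylation of the only unhindered secondary hydroxyl (the tertiary alcohol is inert at −40 °C) and SN2 alkylation of a peroxide anion, a weakly basic α-effect nucleophile, which displaces the allylic mesylate with inversion to set the (3S)-peroxy centre; the perketal cap prevents Kornblum–DeLaMare decomposition.

Step 17
Reactants: 25 the monoperoxyketal bis-silyl ether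
Product: 26 (3S,5aS,6S,7R,9aS)-6-{2-[(5R,6S)-6-[(3S)-3-hydroperoxy-4-methylpent-4-en-1-yl]-5-hydroxy-2,6-dimethylcyclohex-1-en-1-yl]ethyl}-2,2,5a,7-tetramethyldecahydro-1-benzoxepine-3,7-diol (CNP0271099.3)
Conditions: aq. HF (48%), MeCN, 0 °C to rt
Reagents that add atoms: none
Why: Aqueous acid hydrolyses the monoperoxyketal to the hydroperoxide and fluoride cleaves both silyl ethers, without touching any stereocentre; an allylic hydroperoxide tolerates dilute HF.

## Compound list

1 | 2-methylcyclopentane-1,3-dione | CC1C(=O)CCC1=O | starting material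
2 | acrolein | C=CC=O | starting material
3 | 3-(1-methyl-2,5-dioxocyclopentyl)propanal | O=CCCC1(C)C(=O)CCC1=O | intermediate
4 | 2-bromopropene | C=C(C)Br | starting material
5 | 2-methyl-2-[(3R)-4-methyl-3-(trimethylsilyloxy)pent-4-en-1-yl]cyclopentane-1,3-dione (not isolated) | C=C(C)[C@@H](CCC1(C)C(=O)CCC1=O)O[Si](C)(C)C | intermediate
6 | 2-[(3R)-3-hydroxy-4-methylpent-4-en-1-yl]-2-methylcyclopentane-1,3-dione | C=C(C)[C@@H](CCC1(C)C(=O)CCC1=O)O | intermediate
7 | (2R,3R)-3-hydroxy-2-[(3R)-3-hydroxy-4-methylpent-4-en-1-yl]-2-methylcyclopentan-1-one | C=C(C)[C@@H](CC[C@@]1(C)C(=O)CC[C@H]1O)O | intermediate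
8 | (2R,3R)-3-hydroxy-2-methyl-2-[(3R)-4-methyl-3-(triethylsilyloxy)pent-4-en-1-yl]cyclopentan-1-one (not isolated) | C=C(C)[C@@H](CC[C@@]1(C)C(=O)CC[C@H]1O)O[Si](CC)(CC)CC | intermediate
9 | (2R,3R)-3-(tert-butyldimethylsilyloxy)-2-methyl-2-[(3R)-4-methyl-3-(triethylsilyloxy)pent-4-en-1-yl]cyclopentan-1-one | C=C(C)[C@@H](CC[C@@]1(C)C(=O)CC[C@H]1O[Si](C)(C)C(C)(C)C)O[Si](CC)(CC)CC | intermediate
10 | (2R,3R)-3-(tert-butyldimethylsilyloxy)-2,6-dimethyl-2-[(3R)-4-methyl-3-(triethylsilyloxy)pent-4-en-1-yl]cyclohexan-1-one (C6 epimers) | C=C(C)[C@@H](CC[C@@]1(C)C(=O)C(C)CC[C@H]1O[Si](C)(C)C(C)(C)C)O[Si](CC)(CC)CC | intermediate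
11 | potassium enolate of 10 (not isolated) | C=C(C)[C@@H](CC[C@@]1(C)C([O-])=C(C)CC[C@H]1O[Si](C)(C)C(C)(C)C)O[Si](CC)(CC)CC.[K+] | intermediate
12 | (5R,6R)-5-(tert-butyldimethylsilyloxy)-2,6-dimethyl-6-[(3R)-4-methyl-3-(triethylsilyloxy)pent-4-en-1-yl]cyclohex-1-en-1-yl trifluoromethanesulfonate | C=C(C)[C@@H](CC[C@@]1(C)C(OS(=O)(=O)C(F)(F)F)=C(C)CC[C@H]1O[Si](C)(C)C(C)(C)C)O[Si](CC)(CC)CC | intermediate
13 | (1S,2R)-2-methyl-2-[(3S)-4-methyl-3-(4-nitrobenzoyloxy)pent-4-en-1-yl]-3-oxocyclopentyl 4-nitrobenzoate | C=C(C)[C@H](CC[C@@]1(C)C(=O)CC[C@@H]1OC(=O)c1ccc(cc1)[N+](=O)[O-])OC(=O)c1ccc(cc1)[N+](=O)[O-] | intermediate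
14 | (2R,3S)-3-hydroxy-2-[(3S)-3-hydroxy-4-methylpent-4-en-1-yl]-2-methylcyclopentan-1-one | C=C(C)[C@H](CC[C@@]1(C)C(=O)CC[C@@H]1O)O | intermediate
15 | (2R,3S)-2-[(3S)-3-(tert-butyldimethylsilyloxy)-4-methylpent-4-en-1-yl]-3-hydroxy-2-methylcyclopentan-1-one | C=C(C)[C@H](CC[C@@]1(C)C(=O)CC[C@@H]1O)O[Si](C)(C)C(C)(C)C | intermediate
16 | {[(3S,5aR,8aS)-3-(tert-butyldimethylsilyloxy)-2,5a-dimethyl-6-oxooctahydro-2H-cyclopenta[b]oxepin-2-yl]methyl}mercury trifluoroacetate (C2 epimers; not isolated) | O=C1[C@]3(C)CC[C@H](O[Si](C)(C)C(C)(C)C)C(C)(C[Hg]OC(=O)C(F)(F)F)O[C@H]3CC1 | intermediate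
17 | (3S,5aR,8aS)-3-(tert-butyldimethylsilyloxy)-2,2,5a-trimethyloctahydro-6H-cyclopenta[b]oxepin-6-one | O=C1[C@]3(C)CC[C@H](O[Si](C)(C)C(C)(C)C)C(C)(C)O[C@H]3CC1 | intermediate
18 | (3S,5aR,8aS)-3-(tert-butyldimethylsilyloxy)-2,2,5a-trimethyl-3'-vinyloctahydrospiro[cyclopenta[b]oxepine-6,2'-oxirane] (epoxide diastereomers) | C=CC4OC41[C@]3(C)CC[C@H](O[Si](C)(C)C(C)(C)C)C(C)(C)O[C@H]3CC1 | intermediate
19 | (3S,5aS,6S,9aS)-3-(tert-butyldimethylsilyloxy)-6-ethenyl-2,2,5a-trimethyloctahydro-1-benzoxepin-7(2H)-one | C=C[C@H]2[C@]3(C)CC[C@H](O[Si](C)(C)C(C)(C)C)C(C)(C)O[C@H]3CCC2=O | intermediate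
20 | (3S,5aS,6S,7R,9aS)-3-(tert-butyldimethylsilyloxy)-6-ethenyl-2,2,5a,7-tetramethyldecahydro-1-benzoxepin-7-ol | C=C[C@H]2[C@]3(C)CC[C@H](O[Si](C)(C)C(C)(C)C)C(C)(C)O[C@H]3CC[C@@]2(C)O | intermediate
21 | 6-[2-(9-borabicyclo[3.3.1]nonan-9-yl)ethyl] analogue of 20 (not isolated) | C1CC2CCCC(C1)B2CC[C@H]5[C@]6(C)CC[C@H](O[Si](C)(C)C(C)(C)C)C(C)(C)O[C@H]6CC[C@@]5(C)O | intermediate
22 | (3S,5aS,6S,7R,9aS)-3-(tert-butyldimethylsilyloxy)-6-{2-[(5R,6S)-5-(tert-butyldimethylsilyloxy)-2,6-dimethyl-6-[(3R)-4-methyl-3-(triethylsilyloxy)pent-4-en-1-yl]cyclohex-1-en-1-yl]ethyl}-2,2,5a,7-tetramethyldecahydro-1-benzoxepin-7-ol | C=C(C)[C@@H](CC[C@@]1(C)C(CC[C@H]2[C@]3(C)CC[C@H](O[Si](C)(C)C(C)(C)C)C(C)(C)O[C@H]3CC[C@@]2(C)O)=C(C)CC[C@H]1O[Si](C)(C)C(C)(C)C)O[Si](CC)(CC)CC | intermediate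
23 | analogue of 22 with a free (3R)-hydroxyl on the pentenyl chain | C=C(C)[C@@H](CC[C@@]1(C)C(CC[C@H]2[C@]3(C)CC[C@H](O[Si](C)(C)C(C)(C)C)C(C)(C)O[C@H]3CC[C@@]2(C)O)=C(C)CC[C@H]1O[Si](C)(C)C(C)(C)C)O | intermediate
24 | (3R)-methanesulfonate of 23 (not isolated) | C=C(C)[C@@H](CC[C@@]1(C)C(CC[C@H]2[C@]3(C)CC[C@H](O[Si](C)(C)C(C)(C)C)C(C)(C)O[C@H]3CC[C@@]2(C)O)=C(C)CC[C@H]1O[Si](C)(C)C(C)(C)C)OS(C)(=O)=O | intermediate
25 | (3S)-(2-methoxypropan-2-yl)peroxy analogue (monoperoxyketal; side-chain centre inverted) | C=C(C)[C@H](CC[C@@]1(C)C(CC[C@H]2[C@]3(C)CC[C@H](O[Si](C)(C)C(C)(C)C)C(C)(C)O[C@H]3CC[C@@]2(C)O)=C(C)CC[C@H]1O[Si](C)(C)C(C)(C)C)OOC(C)(C)OC | intermediate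
26 | (3S,5aS,6S,7R,9aS)-6-{2-[(5R,6S)-6-[(3S)-3-hydroperoxy-4-methylpent-4-en-1-yl]-5-hydroxy-2,6-dimethylcyclohex-1-en-1-yl]ethyl}-2,2,5a,7-tetramethyldecahydro-1-benzoxepine-3,7-diol | C=C(C)[C@H](CC[C@@]1(C)C(CC[C@H]2[C@]3(C)CC[C@H](O)C(C)(C)O[C@H]3CC[C@@]2(C)O)=C(C)CC[C@H]1O)OO | target

## Step count and risks

Total step count: 17. Longest linear sequence: 14 steps (1, 2, 3, 7–17); the right fragment (steps 4–6) joins at step 14.

Three steps most likely to fail:

Step 12 (the proposed palladium-triggered ring expansion). The π-allyl zwitterion may simply re-close, the ring CH2 may migrate instead of the quaternary carbon, or a dihydrofuran may form. The fallback uses known chemistry, sets out from 17 and comes back at 20. CH2=CHMgBr with CeCl3 adds to ketone 17 to give the tertiary allylic alcohol F1. VO(acac)2 with t-BuOOH epoxidises it to the epoxy alcohol F2. BF3·OEt2 then brings about the established 2,3-epoxy-alcohol semipinacol rearrangement, in which the quaternary carbon migrates to the epoxide carbon as the carbinol becomes the ketone, giving the ring-expanded 6-(hydroxymethyl) ketone F3 (equatorial at C6 after equilibration). MeLi with CeCl3 gives the diol F4, TEMPO with PhI(OAc)2 oxidises the primary alcohol to the hydroxy aldehyde F5, and Ph3P=CH2 converts this into 20.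

Step 16 (invertive peroxide alkylation of an allylic mesylate). The mesylate may ionise or react in the SN2' sense. The fallback sets out from 23 and comes back at 26. CBr4 with PPh3 gives the allylic bromide F6. AgOCOCF3 with anhydrous H2O2 in Et2O (silver-assisted perhydrolysis of an allylic halide, not stereospecific) gives the hydroperoxide as an epimer mixture with some transposed primary isomer. The (3S)-hydroperoxide bis-silyl ether F7 is separated from this by preparative HPLC, and aq. HF in MeCN then gives 26.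

Step 10 (seven-membered alkoxymercuration next to a silyloxy group). Ring closure may be slow against intermolecular capture. The fallback sets out from 15 and comes back at 17. It is a cobalt-hydride hydrogen-atom-transfer hydroalkoxylation (Co(salen) complex of divalent cobalt, N-fluoro-2,4,6-trimethylpyridinium triflate, PhSiH3): the tertiary radical from the 1,1-disubstituted alkene is oxidised and trapped by the ring hydroxyl. This radical–polar crossover route has no organomercury stage and makes no compound outside the list, none F0.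

Further compounds

F0 | step 10 | none | none
F1 | step 12 | (3S,5aR,8aS)-3-(tert-butyldimethylsilyloxy)-6-ethenyl-2,2,5a-trimethyloctahydro-2H-cyclopenta[b]oxepin-6-ol (C6 epimers) | C=CC1(O)[C@]3(C)CC[C@H](O[Si](C)(C)C(C)(C)C)C(C)(C)O[C@H]3CC1
F2 | step 12 | (3S,5aR,8aS)-3-(tert-butyldimethylsilyloxy)-2,2,5a-trimethyl-6-(oxiran-2-yl)octahydro-2H-cyclopenta[b]oxepin-6-ol (diastereomers) | OC1(C2CO2)[C@]3(C)CC[C@H](O[Si](C)(C)C(C)(C)C)C(C)(C)O[C@H]3CC1
F3 | step 12 | 6-(hydroxymethyl) analogue of ketone 19 (CH2OH in place of vinyl; same spatial arrangement) | OC[C@H]2[C@]3(C)CC[C@H](O[Si](C)(C)C(C)(C)C)C(C)(C)O[C@H]3CCC2=O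
F4 | step 12 | 6-(hydroxymethyl) analogue of alcohol 20 (same spatial arrangement) | OC[C@H]2[C@]3(C)CC[C@H](O[Si](C)(C)C(C)(C)C)C(C)(C)O[C@H]3CC[C@@]2(C)O
F5 | step 12 | 6-formyl analogue of alcohol 20 (same spatial arrangement) | O=C[C@H]2[C@]3(C)CC[C@H](O[Si](C)(C)C(C)(C)C)C(C)(C)O[C@H]3CC[C@@]2(C)O
F6 | step 16 | allylic bromide from 23 (configuration at C–Br not defined) | C=C(C)C(Br)CC[C@@]1(C)C(CC[C@H]2[C@]3(C)CC[C@H](O[Si](C)(C)C(C)(C)C)C(C)(C)O[C@H]3CC[C@@]2(C)O)=C(C)CC[C@H]1O[Si](C)(C)C(C)(C)C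
F7 | step 16 | (3S)-hydroperoxide bis(tert-butyldimethylsilyl) ether of 26 | C=C(C)[C@H](CC[C@@]1(C)C(CC[C@H]2[C@]3(C)CC[C@H](O[Si](C)(C)C(C)(C)C)C(C)(C)O[C@H]3CC[C@@]2(C)O)=C(C)CC[C@H]1O[Si](C)(C)C(C)(C)C)OO
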